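A solid charged per volume tempts you to read its charge as a concentration and to keep all of it for fear of slowing the flask, so before you set the solid reagent of the next run, ask how much of it this flask can use.

| flask | left-handed substrate | right-handed substrate | solid reagent | racemization catalyst | remark | time |
|---|---|---|---|---|---|---|
| south-east | 42 mM | 42 mM | 126 mM | 59 µM | run made earlier |  |
| south | 42 mM | 42 mM | 126 mM | 92 µM | run made earlier |  |
| flask | 42 mM | 42 mM | 126 mM | 42 µM |  | 40 h |

| run | time / h | left-handed product / % | right-handed product / % |
|---|---|---|---|
| south-east | 2.00 | 0.5 | 0.1 |
| south-east | 3.00 | 0.9 | 0 |
| south-east | 5.00 | 2.4 | 0.2 |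
| south-east | 8.00 | 2.7 | 1.6 |
| south-east | 15.0 | 8.4 | 2.3 |
| south-east | 25.0 | 12.8 | 4.3 |
| south | 2.00 | 0 | 0.3 |
| south | 3.00 | 0.6 | 1.9 |
| south | 5.00 | 2.3 | 0.3 |
| south | 8.00 | 3.8 | 0.9 |
| south | 15.0 | 8.2 | 2.9 |
| south | 25.0 | 12.9 | 4.6 |

(standard deviation of a reading: 0.5 percentage points)

1. left-handed product and right-handed product together, in percent of the left-handed substrate and right-handed substrate charged together, at 40 h
2. excess of left-handed product over right-handed product in the product at 40 h
3. whether the exchange between left-handed substrate and right-handed substrate keeps pace with the reaction: how far the product's excess at 40 h gets from its value without exchange to its value with instant exchange (above 80% keeps pace, below 20% hardly takes part, else lags behind)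

- partner is single-handed; left-handed substrate and right-handed substrate are mirror images of each other, charged as a racemate, each of them at the stated concentration
- given per volume of solution although it is solid: solid reagent
- the analysis behind the earlier runs scatters by 0.5 percentage points, standard deviation
- at the start none of the solid reagent is in solution
- an excess is the difference of the two amounts in percent of their sum
- an excess is below zero if the other one leads
- the handed part of partner does not stay in what it makes, so the products of the two hands are mirror images too

I take the solid reagent to be the source of the partner, with one partner going into each product formed. Between 15.0 h and 25.0 h the mean total product of the two runs rises from 10.9% to 17.3%, and a straight line carried on to 40 h gives my own estimate of 26.9%. Over both substrates that is a demand D of 22.6 mM of partner. The cover W, the charge of solid reagent divided by D, is 5.58 for this flask; that is above one, so on this estimate the solid reagent is not the limiting reagent up to the asked time. So I would leave substrates and catalyst as they are and charge less solid next time. The pooled readings at 25.0 h give me an excess of 48.6%. The totals there, 17.1% and 17.5%, differ within the scatter, and this flask's 42 µM lies below both loadings, so I leave the pace open.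

The forecast says 27%, 47.5% and, unlike me, keeps pace, from the “steady excess and the insensitivity to loading”.

The flask gives 27.6% with an excess of 48.1%, and the exchange lags behind, getting 61% of the way.

    partner + left-handed substrate → left-handed product (k = 7.60 × 10⁻⁴ /M/s)
    partner + right-handed substrate → right-handed product (k = 2.50 × 10⁻⁴ /M/s)
    left-handed substrate + racemization catalyst ⇌ right-handed substrate + racemization catalyst, rate k3*[racemization catalyst]*[left-handed substrate] forward; the back reaction follows from the equilibrium constant (k = 0.880 /M/s)
    2 racemization catalyst → spent catalyst (k = 0.300 /M/s)
    solid reagent ⇌ partner, rate k5*(cs5 - [partner]) while solid is left; crystals form when [partner] > cs5 (solubility = 5.90 mM, k = 1.40 × 10⁻⁴ /s)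

At 40.0 h this flask still holds 77.8% of its solid reagent as solid, beside 4.85 mM of partner. Counting that dissolved partner with the products, W becomes 4.50, still above one.

For the neighbour charged with 76 mM of solid reagent, W on my demand is 3.36, above one, so I expect the same total of product as in this flask. It gives 27.6% with an excess of 48.1%, and 63.1% of its solid reagent remains solid.

(The data were generated by integration for an exercise, noise included.)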